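**Retrosynthetic overview**
1. Pivotal construction: the pyran O1–C2 bond of the chromene, closed by oxa-6π electrocyclisation of an oxatriene made from 2,4,6-trihydroxybutyrophenone and prenal. It is the only ring that has to be built, and it is built first.
2. Closing the pyran first leaves ring A (the butyrophenone ring) with one free carbon, which takes the CH2 bridge to methylphloracetophenone (ring B) by a Mannich base / o-quinone methide coupling.
3. Every ring carbon is then substituted, so the quaternary (R) centre is made last by enantioselective dearomative C-geranylation at the methyl-bearing carbon of ring B, which also unveils the enolised trione.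
4. Ring order: pyran ring (step 1); ring B is dearomatised, not built (step 3).

Assumption: 1, 2, 5, 9 and Eschenmoser's salt are bought as catalogue chemicals, and the (R) descriptor refers to the tautomer written in the target SMILES.

**Step 1**
Reactants: 1 1-(2,4,6-trihydroxyphenyl)butan-1-one; 2 3-methylbut-2-enal (prenal)
Product: 4 1-(5,7-dihydroxy-2,2-dimethyl-2H-chromen-8-yl)butan-1-one, via oxatriene 3 (not isolated)
Conditions: 2 (1.05 equiv), ethylenediammonium diacetate (10 mol %), toluene/1,4-dioxane 4:1, 100 °C, 6 h
Reagents that add atoms: none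
Why: Amine-catalysed Knoevenagel-type condensation at a ring carbon between two hydroxyls gives 1-oxatriene 3, whose oxa-6π electrocyclisation forms the pyran O–C(CH3)2 bond; closure through the oxygen next to the acyl-bearing carbon gives the 8-acyl chromene (expected major isomer, the 6-acyl isomer being removed by chromatography), and no stereocentre is formed.

**Step 2**
Reactants: 5 1-(2,4,6-trihydroxy-3-methylphenyl)ethan-1-one; 4 1-(5,7-dihydroxy-2,2-dimethyl-2H-chromen-8-yl)butan-1-one
Product: 8 1-[3-[(8-butanoyl-5,7-dihydroxy-2,2-dimethyl-2H-chromen-6-yl)methyl]-2,4,6-trihydroxy-5-methylphenyl]ethan-1-one, via Mannich base 6 (not isolated), via quinone methide 7 (not isolated)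
Conditions: 5, Eschenmoser's salt (1.0 equiv), MeCN, 23 °C, 2 h; then 4 (1.2 equiv), NaOAc (1.2 equiv), 80 °C, 6 h
Reagents that add atoms: Eschenmoser's salt (N,N-dimethylmethylideneammonium iodide), C=[N+](C)C.[I-]
Why: Mannich aminomethylation can only occur at the single free ring carbon of 5; on warming, the Mannich base loses dimethylamine to give o-quinone methide 7, which is captured in a Michael-type Friedel–Crafts addition by the single free carbon (C6) of chromene 4, so the unsymmetrical CH2 bridge forms without a statistical mixture and no stereocentre is formed.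

**Step 3**
Reactants: 8 1-[3-[(8-butanoyl-5,7-dihydroxy-2,2-dimethyl-2H-chromen-6-yl)methyl]-2,4,6-trihydroxy-5-methylphenyl]ethan-1-one; 9 (2E)-3,7-dimethylocta-2,6-dien-1-yl acetate (geranyl acetate)
Product: 10 (4R)-2-acetyl-6-[(8-butanoyl-5,7-dihydroxy-2,2-dimethyl-2H-chromen-6-yl)methyl]-4-[(2E)-3,7-dimethylocta-2,6-dien-1-yl]-3,5-dihydroxy-4-methylcyclohexa-2,5-dien-1-one
Conditions: Pd2(dba)3·CHCl3 (2.5 mol %), DACH-phenyl Trost ligand (7.5 mol %) of the required handedness, 9 (1.1 equiv), Et3N (1.5 equiv), degassed CH2Cl2, 0 °C to 23 °C; aqueous citric acid work-up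
Reagents that add atoms: none
Why: Proposed new method: enantio- and site-selective Pd-catalysed dearomative C-geranylation of a fully substituted bis(acylphloroglucinol)methane – zerovalent palladium bound to the Trost ligand ionises 9 to a π-geranyl complex, and the triethylammonium phenoxide of 8 attacks its unsubstituted terminus (linear product, E geometry kept) through the only ring carbon that is neither acylated nor screened by the diarylmethane bridge, the methyl-bearing carbon of ring B; O-geranyl ethers formed kinetically are re-ionised by the catalyst, whereas the C-alkylated product tautomerises to an acidic enolised β-triketone held as its ammonium enolate, which cannot re-ionise, so the quaternary (R) centre is set once under ligand control, the chiral pocket distinguishing the acetyl flank from the bridge flank of the planar ring (the first run shows which ligand enantiomer gives (R)-10); closest known reaction type: Trost-type Pd-catalysed asymmetric allylic alkylation creating a nucleophile-centred quaternary stereocentre (geranylation and prenylation of 3-substituted oxindoles, intermolecular allylic dearomatisation of naphthols), together with racemic Tsuji–Trost or base-mediated alkylative dearomatisation of acylphloroglucinols.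

**Compound list**
1 | 1-(2,4,6-trihydroxyphenyl)butan-1-one (2,4,6-trihydroxybutyrophenone) | CCCC(=O)c1c(O)cc(O)cc1O | starting material
2 | 3-methylbut-2-enal (prenal) | CC(C)=CC=O | starting material
3 | (6Z)-2-butanoyl-3,5-dihydroxy-6-(3-methylbut-2-en-1-ylidene)cyclohexa-2,4-dien-1-one (1-oxatriene) | CCCC(=O)C1=C(O)C=C(O)/C(=C/C=C(C)C)C1=O | intermediate (not isolated)
4 | 1-(5,7-dihydroxy-2,2-dimethyl-2H-chromen-8-yl)butan-1-one | CCCC(=O)c1c(O)cc(O)c2C=CC(C)(C)Oc12 | intermediate
5 | 1-(2,4,6-trihydroxy-3-methylphenyl)ethan-1-one (methylphloracetophenone) | CC(=O)c1c(O)cc(O)c(C)c1O | starting material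
6 | 1-[3-[(dimethylamino)methyl]-2,4,6-trihydroxy-5-methylphenyl]ethan-1-one (Mannich base) | CC(=O)c1c(O)c(CN(C)C)c(O)c(C)c1O | intermediate (not isolated)
7 | 2-acetyl-3,5-dihydroxy-4-methyl-6-methylidenecyclohexa-2,4-dien-1-one (o-quinone methide) | CC(=O)C1=C(O)C(C)=C(O)C(=C)C1=O | intermediate (not isolated)
8 | 1-[3-[(8-butanoyl-5,7-dihydroxy-2,2-dimethyl-2H-chromen-6-yl)methyl]-2,4,6-trihydroxy-5-methylphenyl]ethan-1-one | CCCC(=O)c1c(O)c(Cc2c(O)c(C)c(O)c(C(C)=O)c2O)c(O)c2C=CC(C)(C)Oc12 | intermediate
9 | (2E)-3,7-dimethylocta-2,6-dien-1-yl acetate (geranyl acetate) | CC(=O)OC/C=C(\C)CCC=C(C)C | starting material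
10 | (4R)-2-acetyl-6-[(8-butanoyl-5,7-dihydroxy-2,2-dimethyl-2H-chromen-6-yl)methyl]-4-[(2E)-3,7-dimethylocta-2,6-dien-1-yl]-3,5-dihydroxy-4-methylcyclohexa-2,5-dien-1-one | CCCC(=O)c1c(O)c(CC2=C(O)[C@@](C)(C/C=C(\C)CCC=C(C)C)C(O)=C(C(C)=O)C2=O)c(O)c2c1OC(C)(C)C=C2 | target

**Totals**
Total step count: 3. Longest linear sequence: 3 (1 → 4 → 8 → 10).

**Three steps most likely to fail**

Step 3 (proposed new step). The risks are incomplete enantiocontrol, competing alkylation at a bridge-bearing carbon or at oxygen, and E/Z leakage through π-σ-π isomerisation of the geranyl complex. The fallback uses known chemistry, sets out from 8 and comes back at 10. Compound 8 is alkylated with geranyl bromide under NaOMe in MeOH at 0 °C (classical base-mediated alkylative dearomatisation of a fully substituted acylphloroglucinol) to give the racemic geranylated dimer F1. This is resolved by preparative HPLC on an amylose tris(3,5-dimethylphenylcarbamate) phase; the (R) fraction is 10 and the (4S)-enantiomer F2 is set aside.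

Step 1. The risks are ring closure through the oxygen para to the acyl group (6-acyl isomer) and a second annulation giving a bis-pyran. The fallback sets out from 1 and comes back at 4, making the closure regiospecific by blocking the para oxygen. Compound 1 is silylated selectively at the non-chelated para hydroxyl (TBSCl 1.0 equiv, imidazole, DMF, 0 °C) to give 1-[4-(tert-butyldimethylsilyloxy)-2,6-dihydroxyphenyl]butan-1-one F3. The same prenal/ethylenediammonium diacetate annulation can then only close through an ortho oxygen and gives 1-[5-(tert-butyldimethylsilyloxy)-7-hydroxy-2,2-dimethyl-2H-chromen-8-yl]butan-1-one F4. Tetrabutylammonium fluoride in THF at 0 °C then releases 4.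

Step 2. The risks are methylene exchange at 80 °C leading to symmetrical dimers, and acid sensitivity of the chromene. The fallback sets out from 4 (with 5) and comes back at 8, moving the electrophilic CH2 to the chromene and generating the quinone methide at room temperature. Compound 4 is treated with Eschenmoser's salt in CH2Cl2 and isolated after NaHCO3 wash as the Mannich base 1-[6-[(dimethylamino)methyl]-5,7-dihydroxy-2,2-dimethyl-2H-chromen-8-yl]butan-1-one F5. MeI in THF converts it to the trimethylammonium iodide F6. Stirring F6 with 5 and NaHCO3 in MeCN/water at 23 °C expels trimethylamine, and the resulting chromene quinone methide is trapped by the free ring carbon of 5 to give 8.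

**Further compounds**
F1 | step 3 | racemic 2-acetyl-6-[(8-butanoyl-5,7-dihydroxy-2,2-dimethyl-2H-chromen-6-yl)methyl]-4-[(2E)-3,7-dimethylocta-2,6-dien-1-yl]-3,5-dihydroxy-4-methylcyclohexa-2,5-dien-1-one | CCCC(=O)c1c(O)c(CC2=C(O)C(C)(C/C=C(\C)CCC=C(C)C)C(O)=C(C(C)=O)C2=O)c(O)c2c1OC(C)(C)C=C2
F2 | step 3 | (4S)-enantiomer of 10 | CCCC(=O)c1c(O)c(CC2=C(O)[C@](C)(C/C=C(\C)CCC=C(C)C)C(O)=C(C(C)=O)C2=O)c(O)c2c1OC(C)(C)C=C2
F3 | step 1 | 1-[4-(tert-butyldimethylsilyloxy)-2,6-dihydroxyphenyl]butan-1-one | CCCC(=O)c1c(O)cc(O[Si](C)(C)C(C)(C)C)cc1O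
F4 | step 1 | 1-[5-(tert-butyldimethylsilyloxy)-7-hydroxy-2,2-dimethyl-2H-chromen-8-yl]butan-1-one | CCCC(=O)c1c(O)cc(O[Si](C)(C)C(C)(C)C)c2C=CC(C)(C)Oc12
F5 | step 2 | 1-[6-[(dimethylamino)methyl]-5,7-dihydroxy-2,2-dimethyl-2H-chromen-8-yl]butan-1-one | CCCC(=O)c1c(O)c(CN(C)C)c(O)c2C=CC(C)(C)Oc12
F6 | step 2 | [(8-butanoyl-5,7-dihydroxy-2,2-dimethyl-2H-chromen-6-yl)methyl]trimethylammonium iodide | CCCC(=O)c1c(O)c(C[N+](C)(C)C)c(O)c2C=CC(C)(C)Oc12.[I-]
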